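The data are simulated from invented constants; noise was put on by code.

The flask holds 8.00 mM of partner against 0.010 M of starting material, so even if every partner landed on starting material, it would take up 80.0% of the charge. Some partner, however, is lost to self-condensation.

| setting | teal | red | flask |
|---|---|---|---|
| starting material | 0.010 M (fed, over 80 s) | 0.0050 M (fed, over 80 s) | 0.010 M (fed, over 80 s) |
| partner | 8 mM | 8 mM | 8.00 mM |
| remark | the very flask that is asked about, followed so far | run made earlier |  |
| time |  |  | 25 min |

| run | time / min | single product / % | other mono adduct / % |
|---|---|---|---|
| teal | 0.250 | 0 | 1 |
| teal | 0.417 | 3 | 3 |
| teal | 0.833 | 3 | 2 |
| teal | 1.50 | 9 | 4 |
| teal | 3.00 | 19 | 4 |
| red | 1.33 | 14 | 0 |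
| red | 2.50 | 20 | 0 |
| red | 5.00 | 23 | 6 |
| red | 10.0 | 29 | 4 |
| red | 20.0 | 31 | 3 |

(each reading ± 2 percentage points)

* the state of affairs at 25 min: stopped, and by what, or still going (forward and back rates have come level / all of the starting material has reacted / the partner has run out first / it is still moving)
* single product at 25 min, in percent of the starting material charged
* other mono adduct at 25 min, in percent of the starting material charged

- the numbers in the tables scatter by 2 percentage points (one standard deviation)
- steps thought possible: starting material + partner -> single product + released group; 2 partner -> self-condensation product; partner + single product -> bis adduct + released group; partner + other mono adduct -> bis adduct + released group; starting material + partner -> other mono adduct + released group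
- the reaction counts as stopped when no species that holds the starting material changes by six tenths of a point or more over the second half of the time
- percentages count the whole charge, also what has not yet gone in

Call the capture share the part of the partner charge that ends on starting material. Red, read from its last mono adducts, gives 21.2%.

Starting material is not steady: both runs feed it in over 80 s, so it climbs from zero while partner is leaving. What I freeze instead is the ratio of the two feeds. Partner leaves by a path proportional to partner times starting material and by one proportional to the square of partner. At a given moment and partner level, the flask has been fed twice red's starting material, so the first path runs up to that factor faster. Two extremes bound the flask: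

If the first path already dominates, capture is unchanged: 17.0% of the charge.

If the first path is weak, capture scales with starting material: 34.0% of the charge.

My estimate takes their geometric mean, 24.0%, divided as in teal's last reading: 19.9% single product and 4.18% other mono adduct.

The forecast differs, with 25% and 3.5%, and expects that the partner has run out first: “No back reaction is listed, so this is partner exhaustion, not equilibrium.”

The flask gives 20.1% and 2.77%, and the partner has run out first, the limiting reagent standing at 0%.

    starting material + partner → single product + released group (k = 1.10 /M/s)
    2 partner → self-condensation product (k = 2.20 /M/s)
    partner + single product → bis adduct + released group (k = 0.0380 /M/s)
    partner + other mono adduct → bis adduct + released group (k = 0.460 /M/s)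
    starting material + partner → other mono adduct + released group (k = 0.160 /M/s)

By self-condensation, partner as charged has a first half-life of 0.473 min, shorter than the 5.6 min it has by the step to single product at 0.264 min. Released group puts the flask's capture at 29.2%, above red's 21.2%. With 0.020 M of partner, the neighbour reaches 24.8% single product, and its capture is 14.5%.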